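**Plan**
1. Retrosynthetic cuts: C12–C13 and the imide (aldol, ammonolysis), C8–C17 (enol triflate coupling), C9–C11 (allylation), C4–C5 (ring A) and C10–C1 (Birch alkylation).
2. Enabling feature: ring B has oxygen at C6 and a carbonyl-level carbon at C8 on either side of C7, with quaternary C10 meta to both. This is the pattern of 3,5-dimethoxybenzoic acid, whose Birch diene offers two diastereotopic enol ethers (C5=C6 and C9=C8) to a C4 cation tethered at C10.
3. Forward order: the C1–C4 tether is made from (R)-epichlorohydrin and 2-bromopropene; Birch reductive alkylation fixes ring B and C10; ring A closes by C4–C5 bond formation; then C9 allyl, C2 chloride, C5 inversion, C8 CH2SiMe3, side chain, and a final desilylative deconjugation to C8=C17.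
4. Stereochemistry: C2 from epichlorohydrin (inverted at chlorination); C10 by group selection in a chair with equatorial silyloxy; C9 by convex-face allylation of the cis-decalin; C5 by kinetic protonation of the α′-enolate; C12/C13 by an Evans syn-aldol.

Key step: step 8

Assumptions: decalin atoms carry labdane numbers (C1–C10, C11–C16 side chain, C17 on C8; α/β as in that series), and spent organometallic reagents are booked as the salts left after an aqueous NH4Cl quench.

**Step 1**
Reactants: 1 2-bromopropene; 2 (R)-epichlorohydrin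
Product: 4 (2R)-1-chloro-4-methylpent-4-en-2-ol, via isopropenylmagnesium bromide 3 (not isolated)
Conditions: Mg, THF, 40 °C; then CuI (10 mol %), 2, THF, −40 → −20 °C; aq NH4Cl
Reagents that add atoms: none
Why: Copper-catalysed Grignard opening of the epoxide at its unsubstituted carbon leaves the C–Cl bond and the stereocentre of 2 untouched.

**Step 2**
Reactants: 4 (2R)-1-chloro-4-methylpent-4-en-2-ol
Product: 5 (2R)-2-(2-methylprop-2-en-1-yl)oxirane
Conditions: powdered NaOH, Et2O, 0 °C → rt
Reagents that add atoms: none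
Why: Intramolecular Williamson closure of the chlorohydrin (3-exo-tet) does not break the C–O bond of the stereocentre.

**Step 3**
Reactants: 5 (2R)-2-(2-methylprop-2-en-1-yl)oxirane
Product: 6 2-methyl-1-[(2R)-oxiran-2-yl]propan-2-ol
Conditions: Co(acac)2 (20 mol %), PhSiH3, O2 (1 atm), THF, rt; then aq Na2S2O3
Reagents that add atoms: dioxygen, O=O
Why: Mukaiyama hydration gives the Markovnikov tertiary alcohol from the 1,1-disubstituted alkene under neutral conditions that should spare the epoxide.

**Step 4**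
Reactants: 7 3,5-dimethoxybenzoic acid; 6 2-methyl-1-[(2R)-oxiran-2-yl]propan-2-ol
Product: 10 (3S)-3-(2-hydroxy-2-methylpropyl)-7,9-dimethoxy-2-oxaspiro[4.5]deca-6,9-dien-1-one, via dilithium (3,5-dimethoxycyclohexa-2,5-dien-1-ylidene)methanediolate 8 (not isolated), via 1-[(2S)-2,4-dihydroxy-4-methylpentyl]-3,5-dimethoxycyclohexa-2,5-diene-1-carboxylic acid 9 (not isolated)
Conditions: Li (3.3 equiv), NH3–THF, −78 °C; then 6, −78 → −33 °C; NH4Cl; aq NaH2PO4 (pH 5), 0 °C; concentrate from PhMe, 40 °C
Reagents that add atoms: none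
Why: Birch reductive alkylation, in which the carboxylate dienolate is C-alkylated at the ipso carbon (future C10) by the terminal epoxide carbon (the lithium amide formed deprotonates the tertiary alcohol), and the α-quaternary γ-hydroxy acid should lactonise on mild acidification.

**Step 5**
Reactants: 10 spirolactone
Product: 11 (3S)-3-(2-hydroxy-2-methylpropyl)-7,9-dimethoxy-2-oxaspiro[4.5]deca-6,9-dien-1-ol (lactol, both anomers)
Conditions: DIBAL-H (2.2 equiv), CH2Cl2, −78 °C; Rochelle salt
Reagents that add atoms: none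
Why: Partial reduction of the hindered lactone stops at the lactol at −78 °C; the anomeric centre is removed in the next step.

**Step 6**
Reactants: 11 lactol
Product: 13 (4S)-5-(3,5-dimethoxy-1-methylcyclohexa-2,5-dien-1-yl)-2-methylpentane-2,4-diol, via the N′-tosylhydrazone of 1-[(2S)-2,4-dihydroxy-4-methylpentyl]-3,5-dimethoxycyclohexa-2,5-diene-1-carbaldehyde 12 (not isolated)
Conditions: TsNHNH2, THF, 4 Å MS, 50 °C; then NaBH4, THF–MeOH, 65 °C
Reagents that add atoms: none
Why: Caglioti reduction, in which the lactol reacts as its hydroxy aldehyde (no α-hydrogen) and the tosylhydrazone is reduced with loss of N2 and sulfinate to the C10 methyl group under basic conditions that should spare both enol ethers and the 1,4-diene.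

**Step 7**
Reactants: 13 diol
Product: 14 (4S)-4-[(tert-butyldimethylsilyl)oxy]-5-(3,5-dimethoxy-1-methylcyclohexa-2,5-dien-1-yl)-2-methylpentan-2-ol
Conditions: TBSCl, imidazole, DMF, rt
Reagents that add atoms: tert-butyldimethylsilyl chloride, CC(C)(C)[Si](C)(C)Cl
Why: Silylation with TBSCl/imidazole is selective for the secondary over the tertiary hydroxyl.

**Step 8**
Reactants: 14 tertiary alcohol with C2 silyl ether and bis-enol-ether diene
Product: 15 (2R,5R,10R)-2-[(tert-butyldimethylsilyl)oxy]-8-methoxy-4,4,10-trimethyl-cis-decal-8-en-6-one (5β-H, cis-fused; silyloxy cis to the C10 methyl)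
Conditions: 2,6-di-tert-butyl-4-methylpyridine (1.2 equiv), TiCl4 (2.5 equiv), CH2Cl2, −78 → −45 °C; then cold sat. aq NaHCO3
Reagents that add atoms: water, O
Why: Proposed new method: TiCl4 converts the tertiary alcohol into its titanate (the HCl is taken up by the hindered pyridine) and ionises it to the C4 cation, which is captured in a six-membered chair by the nucleophilic carbon of one enol ether to form C4–C5; the C6 oxocarbenium ion collapses to the α-chloro ether and is hydrolysed to the ketone on quench, while the untouched C8=C9 enol ether survives. The closest known reactions are the Lewis-acid α-tert-alkylation of silyl enol ethers with tert-alkyl chlorides, the Lewis-acid addition of tert-alkyl chlorides to alkyl vinyl ethers, and diastereotopic-group-selective Prins cyclisations of Birch-derived cyclohexa-1,4-dienes. Ring A closes in a 6-exo mode with respect to the C5=C6 π bond. C10 becomes stereogenic by group selection: in the chair the C2 silyloxy group is equatorial and then lies cis to the C10 methyl, whereas attack on the other enol ether would place it axial and syn to the C10–C9 bond; C5 is set by bond formation on the ring-B face that carries the tether, which gives the cis-fused decalin. The step needs ring closure to outrun E1 loss and protonation or conjugation of the 1,4-diene, which the low temperature, the proton trap and the short tether should secure.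

**Step 9**
Reactants: 15 cis-fused keto enol ether
Product: 17 (2R,5R,9R,10R)-9-allyl-2-[(tert-butyldimethylsilyl)oxy]-8-methoxy-4,4,10-trimethyl-cis-decal-7-en-6-one (9β-allyl), via the lithium C6 dienolate of 15 (C6–OLi, C6=C7, C8(OMe)=C9) 16 (not isolated)
Conditions: LDA (1.05 equiv), THF, −78 °C; DMPU, allyl bromide, −78 → −30 °C
Reagents that add atoms: allyl bromide, C=CCBr
Why: γ-Alkylation of a β-alkoxy dienolate (as with tetronate and 3-alkoxycrotonate anions), in which LDA removes the doubly activated C7–H and the dienolate should be allylated at C9 on the convex face of the cis-decalin (syn to the C10 methyl, anti to ring A), the product falling into conjugation as the vinylogous ester.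

**Step 10**
Reactants: 17 silyl ether
Product: 18 (2R,5R,9R,10R)-9-allyl-2-hydroxy-8-methoxy-4,4,10-trimethyl-cis-decal-7-en-6-one
Conditions: HF·pyridine, pyridine–THF, 0 °C → rt
Reagents that add atoms: none
Why: Fluoride-mediated cleavage of the secondary TBS ether under buffered conditions that a vinylogous ester and an allyl group tolerate.

**Step 11**
Reactants: 18 2β-alcohol
Product: 19 (2S,5R,9R,10R)-9-allyl-2-chloro-8-methoxy-4,4,10-trimethyl-cis-decal-7-en-6-one (2α-chloride)
Conditions: PPh3, CCl4, MeCN, 60 °C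
Reagents that add atoms: carbon tetrachloride, ClC(Cl)(Cl)Cl
Why: Appel reaction, in which chloride displaces the oxyphosphonium group by SN2 from the α face (anti to the C10 and 4β methyl groups) and inverts C2 to the 2α-chloride.

**Step 12**
Reactants: 19 cis-fused chloride
Product: 21 (2S,5S,9R,10R)-9-allyl-2-chloro-8-methoxy-4,4,10-trimethyl-trans-decal-7-en-6-one, via the lithium α′-enolate of 19 (C5=C6–OLi) 20 (not isolated)
Conditions: LDA (2 equiv), THF, −78 → −30 °C; then AcOH, THF, −78 °C
Reagents that add atoms: none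
Why: Kinetic α′-deprotonation of the 3-alkoxy-enone (Stork–Danheiser regiochemistry) followed by kinetic protonation of the enolate at C5 from the α face, opposite the C10 and 4β methyl groups and the 9β-allyl group, should give the trans fusion without relying on the finely balanced cis/trans equilibrium of 4,4,10-trimethyl-6-decalones.

**Step 13**
Reactants: 21 trans-fused vinylogous ester
Product: 22 (2S,5S,9R,10R)-9-allyl-2-chloro-4,4,10-trimethyl-trans-decalin-6,8-dione
Conditions: 1 M HCl, THF, rt
Reagents that add atoms: water, O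
Why: Acid hydrolysis of the vinylogous ester (water adds at C8, methanol leaves) gives the β-diketone under conditions mild enough that the hindered C5 and C9 methines should not enolise.

**Step 14**
Reactants: 22 β-diketone
Product: 23 (2S,5S,9R,10R)-9-allyl-2-chloro-4,4,10-trimethyl-6-oxo-trans-decal-7-en-8-yl trifluoromethanesulfonate
Conditions: Tf2O, Et3N, CH2Cl2, −78 °C
Reagents that add atoms: trifluoromethanesulfonic anhydride, O=S(=O)(OS(=O)(=O)C(F)(F)F)C(F)(F)F
Why: Enol triflate formation of the β-diketone should occur at O8, which is flanked only by the C11 methylene, because O6 is shielded by the C4 gem-dimethyl group.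

**Step 15**
Reactants: 23 enol triflate
Product: 24 (2S,5S,9R,10R)-9-allyl-2-chloro-4,4,10-trimethyl-8-[(trimethylsilyl)methyl]-trans-decal-7-en-6-one
Conditions: Me3SiCH2MgCl, Pd(PPh3)4 (5 mol %), THF, 0 °C → rt
Reagents that add atoms: (trimethylsilyl)methylmagnesium chloride, C[Si](C)(C)C[Mg]Cl
Why: Kumada coupling of the β-acyl vinyl triflate, whose oxidative addition is fast, installs C17 as a silylmethyl group while the hindered C6 carbonyl, the alkyl chloride and the allyl group should be left alone.

**Step 16**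
Reactants: 24 allyl enone
Product: 25 2-[(2S,5S,9R,10R)-2-chloro-4,4,10-trimethyl-6-oxo-8-[(trimethylsilyl)methyl]-trans-decal-7-en-9-yl]acetaldehyde
Conditions: OsO4 (2 mol %), NaIO4, 2,6-lutidine, dioxane–H2O (3:1), rt
Reagents that add atoms: sodium periodate (terminal oxidant, via OsO4), [Na+].[O-]I(=O)(=O)=O
Why: Lemieux–Johnson cleavage, in which osmium tetroxide attacks the monosubstituted allyl alkene in preference to the trisubstituted conjugated C7=C8 bond and periodate cleaves the diol to the C12 aldehyde.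

**Step 17**
Reactants: 26 (R)-4-benzyloxazolidin-2-one; 27 methyl 4-chloro-4-oxobutanoate
Product: 28 methyl 4-[(4R)-4-benzyl-2-oxo-1,3-oxazolidin-3-yl]-4-oxobutanoate
Conditions: Et3N, DMAP (10 mol %), CH2Cl2, 0 °C → rt
Reagents that add atoms: none
Why: DMAP-catalysed N-acylation of the oxazolidinone by the acid chloride.

**Step 18**
Reactants: 28 acyl oxazolidinone; 25 aldehyde
Product: 30 methyl (3R,4S)-3-{[(4R)-4-benzyl-2-oxo-1,3-oxazolidin-3-yl]carbonyl}-5-[(2S,5S,9R,10R)-2-chloro-4,4,10-trimethyl-6-oxo-8-[(trimethylsilyl)methyl]-trans-decal-7-en-9-yl]-4-hydroxypentanoate (12S,13R), via the (Z)-di-n-butylboron enolate of 28 29 (not isolated)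
Conditions: 28, n-Bu2BOTf, i-Pr2NEt, CH2Cl2, −78 → 0 °C; then 25, −78 → 0 °C; pH 7 buffer, MeOH, H2O2, 0 °C
Reagents that add atoms: none
Why: Evans syn-aldol, in which the Z-boron enolate (formed at the imide α-carbon) adds to the aldehyde through a closed six-membered transition state and the (R)-benzyl auxiliary sets 12S and 13R.

**Step 19**
Reactants: 30 aldol adduct
Product: 31 (3R)-3-{(1S)-2-[(2S,5S,9R,10R)-2-chloro-4,4,10-trimethyl-6-oxo-8-[(trimethylsilyl)methyl]-trans-decal-7-en-9-yl]-1-hydroxyethyl}pyrrolidine-2,5-dione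
Conditions: NH3 (7 M in MeOH), 0 °C → rt
Reagents that add atoms: ammonia, N
Why: Ammonolysis turns the ester (or the γ-lactone it may form with the C12 hydroxyl) into the primary amide, whose nitrogen displaces the oxazolidinone intramolecularly to close the succinimide and release the auxiliary.

**Step 20**
Reactants: 31 silylmethyl enone imide
Product: 32 haterumaimide G, (2S,5S,9S,10R,12S,13R)
Conditions: TBAF, AcOH (1:1.2), THF, 0 °C
Reagents that add atoms: none
Why: Fluoride cleaves the C–Si bond of the vinylogous α-silyl ketone to the C6 dienolate, whose kinetic α-protonation at C7 by acetic acid should give the deconjugated exocyclic C8=C17 alkene (desilylative deconjugation) under buffered conditions.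

**Compound list**
1 | 2-bromopropene | CC(Br)=C | starting material
2 | (R)-epichlorohydrin | ClC[C@H]1CO1 | starting material
3 | isopropenylmagnesium bromide | CC(=C)[Mg]Br | intermediate
4 | (2R)-1-chloro-4-methylpent-4-en-2-ol | ClC[C@H](O)CC(C)=C | intermediate
5 | (2R)-2-(2-methylprop-2-en-1-yl)oxirane | C=C(C)C[C@@H]1CO1 | intermediate
6 | 2-methyl-1-[(2R)-oxiran-2-yl]propan-2-ol | CC(C)(O)C[C@@H]1CO1 | intermediate
7 | 3,5-dimethoxybenzoic acid | COc1cc(OC)cc(C(=O)O)c1 | starting material
8 | dilithium (3,5-dimethoxycyclohexa-2,5-dien-1-ylidene)methanediolate | [Li+].[Li+].[O-]C([O-])=C1C=C(OC)CC(OC)=C1 | intermediate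
9 | 1-[(2S)-2,4-dihydroxy-4-methylpentyl]-3,5-dimethoxycyclohexa-2,5-diene-1-carboxylic acid | COC1=CC(C[C@H](O)CC(C)(C)O)(C(=O)O)C=C(OC)C1 | intermediate
10 | (3S)-3-(2-hydroxy-2-methylpropyl)-7,9-dimethoxy-2-oxaspiro[4.5]deca-6,9-dien-1-one | COC1=CC2(C=C(OC)C1)C[C@@H](CC(C)(C)O)OC2=O | intermediate
11 | (3S)-3-(2-hydroxy-2-methylpropyl)-7,9-dimethoxy-2-oxaspiro[4.5]deca-6,9-dien-1-ol (both anomers) | COC1=CC2(C=C(OC)C1)C[C@@H](CC(C)(C)O)OC2O | intermediate
12 | N′-tosylhydrazone of 1-[(2S)-2,4-dihydroxy-4-methylpentyl]-3,5-dimethoxycyclohexa-2,5-diene-1-carbaldehyde | COC1=CC(C[C@H](O)CC(C)(C)O)(C=NNS(=O)(=O)c2ccc(C)cc2)C=C(OC)C1 | intermediate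
13 | (4S)-5-(3,5-dimethoxy-1-methylcyclohexa-2,5-dien-1-yl)-2-methylpentane-2,4-diol | COC1=CC(C)(C[C@H](O)CC(C)(C)O)C=C(OC)C1 | intermediate
14 | (4S)-4-[(tert-butyldimethylsilyl)oxy]-5-(3,5-dimethoxy-1-methylcyclohexa-2,5-dien-1-yl)-2-methylpentan-2-ol | COC1=CC(C)(C[C@H](O[Si](C)(C)C(C)(C)C)CC(C)(C)O)C=C(OC)C1 | intermediate
15 | (2R,5R,10R)-2-[(tert-butyldimethylsilyl)oxy]-8-methoxy-4,4,10-trimethyl-cis-decal-8-en-6-one | COC=1CC(=O)[C@@H]2C(C)(C)C[C@@H](O[Si](C)(C)C(C)(C)C)C[C@]2(C)C=1 | intermediate
16 | lithium C6 dienolate of 15 | [Li+].COC=1C=C([O-])[C@@H]2C(C)(C)C[C@@H](O[Si](C)(C)C(C)(C)C)C[C@]2(C)C=1 | intermediate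
17 | (2R,5R,9R,10R)-9-allyl-2-[(tert-butyldimethylsilyl)oxy]-8-methoxy-4,4,10-trimethyl-cis-decal-7-en-6-one | COC1=CC(=O)[C@@H]2C(C)(C)C[C@@H](O[Si](C)(C)C(C)(C)C)C[C@]2(C)[C@H]1CC=C | intermediate
18 | (2R,5R,9R,10R)-9-allyl-2-hydroxy-8-methoxy-4,4,10-trimethyl-cis-decal-7-en-6-one | COC1=CC(=O)[C@@H]2C(C)(C)C[C@@H](O)C[C@]2(C)[C@H]1CC=C | intermediate
19 | (2S,5R,9R,10R)-9-allyl-2-chloro-8-methoxy-4,4,10-trimethyl-cis-decal-7-en-6-one | COC1=CC(=O)[C@@H]2C(C)(C)C[C@H](Cl)C[C@]2(C)[C@H]1CC=C | intermediate
20 | lithium α′-enolate (C5=C6–OLi) of 19 | [Li+].COC1=CC([O-])=C2C(C)(C)C[C@H](Cl)C[C@]2(C)[C@H]1CC=C | intermediate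
21 | (2S,5S,9R,10R)-9-allyl-2-chloro-8-methoxy-4,4,10-trimethyl-trans-decal-7-en-6-one | COC1=CC(=O)[C@H]2C(C)(C)C[C@H](Cl)C[C@]2(C)[C@H]1CC=C | intermediate
22 | (2S,5S,9R,10R)-9-allyl-2-chloro-4,4,10-trimethyl-trans-decalin-6,8-dione | O=C1CC(=O)[C@H]2C(C)(C)C[C@H](Cl)C[C@]2(C)[C@H]1CC=C | intermediate
23 | (2S,5S,9R,10R)-9-allyl-2-chloro-4,4,10-trimethyl-6-oxo-trans-decal-7-en-8-yl triflate | FC(F)(F)S(=O)(=O)OC1=CC(=O)[C@H]2C(C)(C)C[C@H](Cl)C[C@]2(C)[C@H]1CC=C | intermediate
24 | (2S,5S,9R,10R)-9-allyl-2-chloro-4,4,10-trimethyl-8-[(trimethylsilyl)methyl]-trans-decal-7-en-6-one | C[Si](C)(C)CC1=CC(=O)[C@H]2C(C)(C)C[C@H](Cl)C[C@]2(C)[C@H]1CC=C | intermediate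
25 | 2-[(2S,5S,9R,10R)-2-chloro-4,4,10-trimethyl-6-oxo-8-[(trimethylsilyl)methyl]-trans-decal-7-en-9-yl]acetaldehyde | C[Si](C)(C)CC1=CC(=O)[C@H]2C(C)(C)C[C@H](Cl)C[C@]2(C)[C@H]1CC=O | intermediate
26 | (R)-4-benzyloxazolidin-2-one | O=C1N[C@H](Cc2ccccc2)CO1 | starting material
27 | methyl 4-chloro-4-oxobutanoate | COC(=O)CCC(Cl)=O | starting material
28 | methyl 4-[(4R)-4-benzyl-2-oxo-1,3-oxazolidin-3-yl]-4-oxobutanoate | COC(=O)CCC(=O)N1[C@H](Cc2ccccc2)COC1=O | intermediate
29 | (Z)-di-n-butylboron enolate of 28 | CCCCB(CCCC)O/C(=C\CC(=O)OC)N1[C@H](Cc2ccccc2)COC1=O | intermediate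
30 | Evans aldol adduct (12S,13R) of 25 and 28 | C[Si](C)(C)CC1=CC(=O)[C@H]2C(C)(C)C[C@H](Cl)C[C@]2(C)[C@H]1C[C@H](O)[C@@H](CC(=O)OC)C(=O)N1[C@H](Cc2ccccc2)COC1=O | intermediate
31 | (3R)-3-{(1S)-2-[(2S,5S,9R,10R)-2-chloro-4,4,10-trimethyl-6-oxo-8-[(trimethylsilyl)methyl]-trans-decal-7-en-9-yl]-1-hydroxyethyl}pyrrolidine-2,5-dione | C[Si](C)(C)CC1=CC(=O)[C@H]2C(C)(C)C[C@H](Cl)C[C@]2(C)[C@H]1C[C@H](O)[C@H]1CC(=O)NC1=O | intermediate
32 | haterumaimide G | C=C1CC(=O)[C@H]2C(C)(C)C[C@H](Cl)C[C@]2(C)[C@H]1C[C@H](O)[C@H]1CC(=O)NC1=O | target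

**Step count**
Total: 20 steps. Longest linear sequence: 19 steps (steps 1–16 and 18–20); step 17 is a one-step branch for the aldol partner.

**Steps most likely to fail**

Step 8. The titanate may release HCl faster than the pyridine traps it, so that the dienol ether is protonated, shifts into conjugation or hydrolyses before ring closure. The cation may also be lost by E1 elimination, or the two enol ether carbons may not be discriminated. The fallback uses known chemistry and gives up group selection. It sets out from 14. Oxalic acid in wet THF hydrolyses both enol ethers to 5-{(2S)-2-[(tert-butyldimethylsilyl)oxy]-4-hydroxy-4-methylpentyl}-5-methylcyclohexane-1,3-dione F1. Trimethylsilyldiazomethane re-forms one vinylogous methyl ester, 3-methoxy-5-methyl-5-{(2S)-2-silyloxy-4-hydroxy-4-methylpentyl}cyclohex-2-enone F2, as both C10 epimers. 1-Chloro-N,N,2-trimethylpropenylamine exchanges the tertiary hydroxyl for chloride to give the tertiary chloride F3. Kinetic α′-enolisation (LDA, then TMSCl) gives the 2-silyloxy diene F4. TiCl4 at −78 °C then closes ring A by α-tert-alkylation of the silyl enol ether with the tertiary chloride, giving the cis-fused vinylogous ester (2R,5R,10R)-2-silyloxy-8-methoxy-4,4,10-trimethyl-cis-decal-7-en-6-one F5, which is separated from its C10 epimer. LDA deprotonates F5 at C9 to the dienolate 16, and allylation returns the route at 17.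

Step 12. Deprotonation at the hindered C5–H may be slower than at the γ C9–H, so that the dienolate is reprotonated with C5 unchanged, or the axial-chloride conformer may lose HCl by E2. The fallback replaces kinetic by thermodynamic control. It sets out from 19, which is equilibrated with NaOMe in MeOH at 50 °C by reversible α′-enolisation; with the 2α-chloride in place only the trans-fused chair keeps the C–Cl bond equatorial. The trans isomer 21 is separated, the recovered 19 is resubmitted, and the route resumes at 21; no new compound is made.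

Step 9. The dienolate may be allylated at C7 or on oxygen instead of at C9, or on the concave face. The fallback sets out from 15. Oxalic acid in wet THF hydrolyses the remaining enol ether to the cis-fused dione (2R,5R,10R)-2-silyloxy-4,4,10-trimethyl-cis-decalin-6,8-dione F6. Its dianion (LDA, 2.2 equiv, DMPU) is allylated at the terminal, less hindered C9 (γ-alkylation of a 1,3-diketone dianion) to give the 9β-allyl dione F7. O-Methylation with trimethylsilyldiazomethane at the less hindered O8 returns the route at 17.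

**Further compounds**
F1 | step 8 | 5-{(2S)-2-[(tert-butyldimethylsilyl)oxy]-4-hydroxy-4-methylpentyl}-5-methylcyclohexane-1,3-dione | CC(C)(O)C[C@@H](O[Si](C)(C)C(C)(C)C)CC1(C)CC(=O)CC(=O)C1
F2 | step 8 | 5-{(2S)-2-[(tert-butyldimethylsilyl)oxy]-4-hydroxy-4-methylpentyl}-3-methoxy-5-methylcyclohex-2-en-1-one (both C5 epimers) | COC1=CC(=O)CC(C)(C[C@H](O[Si](C)(C)C(C)(C)C)CC(C)(C)O)C1
F3 | step 8 | 5-{(2S)-2-[(tert-butyldimethylsilyl)oxy]-4-chloro-4-methylpentyl}-3-methoxy-5-methylcyclohex-2-en-1-one (both C5 epimers) | COC1=CC(=O)CC(C)(C[C@H](O[Si](C)(C)C(C)(C)C)CC(C)(C)Cl)C1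
F4 | step 8 | 5-{(2S)-2-[(tert-butyldimethylsilyl)oxy]-4-chloro-4-methylpentyl}-1-methoxy-5-methyl-3-(trimethylsilyloxy)cyclohexa-1,3-diene (both C5 epimers) | COC1=CC(O[Si](C)(C)C)=CC(C)(C[C@H](O[Si](C)(C)C(C)(C)C)CC(C)(C)Cl)C1
F5 | step 8 | (2R,5R,10R)-2-[(tert-butyldimethylsilyl)oxy]-8-methoxy-4,4,10-trimethyl-cis-decal-7-en-6-one | COC1=CC(=O)[C@@H]2C(C)(C)C[C@@H](O[Si](C)(C)C(C)(C)C)C[C@]2(C)C1
F0 | step 12 | none | none
F6 | step 9 | (2R,5R,10R)-2-[(tert-butyldimethylsilyl)oxy]-4,4,10-trimethyl-cis-decalin-6,8-dione | O=C1CC(=O)[C@@H]2C(C)(C)C[C@@H](O[Si](C)(C)C(C)(C)C)C[C@]2(C)C1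
F7 | step 9 | (2R,5R,9R,10R)-9-allyl-2-[(tert-butyldimethylsilyl)oxy]-4,4,10-trimethyl-cis-decalin-6,8-dione | O=C1CC(=O)[C@@H]2C(C)(C)C[C@@H](O[Si](C)(C)C(C)(C)C)C[C@]2(C)[C@H]1CC=C
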